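The coumarin is cut at the lactone O1–C8a bond, which opens the pyranone ring to an (E)-cinnamic acid. Because the benzene ring carries methoxy groups at C6 and C8 flanking the C7 ether, the opened arene is a symmetric 3,5-dimethoxy-4-alkoxyphenyl unit (the sinapic acid pattern) with two equivalent ortho C–H carbons. A single riboflavin-photocatalysed operation turns the E-acid into its Z isomer and oxidatively bonds the carboxyl oxygen to an ortho carbon, closing the pyranone ring and delivering the target. The precursor is sinapic acid etherified at its phenol with the complete (2R,3R)-epoxy side chain, which comes from geraniol by asymmetric epoxidation and a singlet-oxygen ene reaction, joined by Mitsunobu coupling.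

Key step: step 6

Remark on the chemistry: both oxirane carbons of the target are R, which corresponds to (2R,3R)-2,3-epoxygeraniol. These are the only stereocentres; step 1 sets them and no later step acts on them.

Step 1
Reactants: 1 geraniol
Product: 2 (2R,3R)-2,3-epoxygeraniol
Conditions: Ti(OiPr)4 (5 mol %), D-(−)-DET (7 mol %), TBHP, 4 Å MS, CH2Cl2, −20 °C
Reagents that add atoms: tert-butyl hydroperoxide, CC(C)(C)OO
Why: Katsuki–Sharpless asymmetric epoxidation, in which the allylic alkoxide and the peroxide bind to the titanium tartrate so that only the 2,3-alkene reacts; the D-(−)-tartrate ligand directs oxygen to the enantioface that makes C2 and C3 both R (natural L-(+)-tartrate gives the 2S,3S mirror image), and the remote 6,7-alkene has no directing hydroxyl and stays intact.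

Step 2
Reactants: 2 (2R,3R)-2,3-epoxygeraniol
Product: 4 [(2R,3R)-3-[(E)-4-hydroxy-4-methylpent-2-en-1-yl]-3-methyloxiran-2-yl]methanol, via tertiary allylic hydroperoxide 3 (not isolated)
Conditions: O2, TPP (cat.), visible light, CH2Cl2, 0 °C; then PPh3, 0 °C to rt
Reagents that add atoms: dioxygen (reacting as singlet oxygen), O=O
Why: Schenck ene reaction, in which singlet oxygen bonds to the fully substituted carbon of the only alkene and abstracts an allylic hydrogen from the chain CH2, moving the double bond into the E-1,2-disubstituted position to give hydroperoxide 3, which PPh3 reduces in the same pot; no stereocentre is formed or touched, and the secondary isopropenyl regioisomer from methyl-hydrogen abstraction is expected in a comparable amount and is removed by chromatography.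

Step 3
Reactants: 5 sinapic acid
Product: 6 methyl sinapate
Conditions: MeOH, H2SO4 (cat.), reflux
Reagents that add atoms: methanol, CO
Why: Fischer esterification in excess methanol masks the carboxylic acid, which would otherwise be the Mitsunobu nucleophile, and leaves the phenol and the E-alkene unchanged.

Step 4
Reactants: 4 [(2R,3R)-3-[(E)-4-hydroxy-4-methylpent-2-en-1-yl]-3-methyloxiran-2-yl]methanol and 6 methyl sinapate
Product: 7 methyl (E)-3-(4-{[(2R,3R)-3-[(E)-4-hydroxy-4-methylpent-2-en-1-yl]-3-methyloxiran-2-yl]methoxy}-3,5-dimethoxyphenyl)acrylate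
Conditions: PPh3, DIAD, THF, 0 °C to rt
Reagents that add atoms: none
Why: Mitsunobu etherification, in which the primary hydroxyl of 4 is activated as an alkoxyphosphonium ion and displaced by the phenoxide of 6 in an SN2 reaction at CH2; the tertiary allylic hydroxyl is too hindered to be activated and the epoxide carbons are not involved.

Step 5
Reactants: 7 methyl (E)-3-(4-{[(2R,3R)-3-[(E)-4-hydroxy-4-methylpent-2-en-1-yl]-3-methyloxiran-2-yl]methoxy}-3,5-dimethoxyphenyl)acrylate
Product: 8 (E)-3-(4-{[(2R,3R)-3-[(E)-4-hydroxy-4-methylpent-2-en-1-yl]-3-methyloxiran-2-yl]methoxy}-3,5-dimethoxyphenyl)acrylic acid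
Conditions: LiOH·H2O, THF/MeOH/H2O, rt; then AcOH to pH 5, 0 °C
Reagents that add atoms: lithium hydroxide, [Li+].[OH-]
Why: Saponification by acyl–oxygen cleavage, to which the trisubstituted epoxide, the tertiary alcohol and the aryl ether are inert at room temperature; acidification with acetic acid frees the cinnamic acid without exposing the epoxide to strong acid, and the acid is used directly.

Step 6
Reactants: 8 (E)-3-(4-{[(2R,3R)-3-[(E)-4-hydroxy-4-methylpent-2-en-1-yl]-3-methyloxiran-2-yl]methoxy}-3,5-dimethoxyphenyl)acrylic acid
Product: 10 CNP0325711.2 (target) 7-{[(2R,3R)-3-[(E)-4-hydroxy-4-methylpent-2-en-1-yl]-3-methyloxiran-2-yl]methoxy}-6,8-dimethoxy-2H-chromen-2-one, via Z-acid 9 (not isolated)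
Conditions: (−)-riboflavin (5 mol %), O2 (1 atm), 402 nm LEDs, MeCN/MeOH (1:1), rt
Reagents that add atoms: none
Why: Photoexcited riboflavin first acts as a triplet sensitiser and converts E-acid 8 into Z-acid 9, in which the carboxyl group sits beside an ortho C–H; the excited flavin then removes one electron from the trialkoxyarene, the carboxylate oxygen adds to the ortho carbon of the radical cation, and loss of a second electron and a proton rearomatises the ring while O2 reoxidises the reduced flavin and ends as H2O2. The closest known reaction type is the riboflavin-photocatalysed isomerisation and oxidative lactonisation of E-cinnamic acids to coumarins, and the untested features here (no β-substituent, three alkoxy groups, an epoxide in the side chain) are what make this the risk-bearing step. The pyranone ring closes in a six-membered, 6-endo-type attack of oxygen on the ortho carbon (O1–C8a), preferred over 5-exo ipso attack because only the ortho adduct can regain aromaticity by deprotonation. No stereocentre is formed, and the two epoxide centres are remote from the chromophore and untouched. Regioselectivity needs no control element because the two ortho carbons of the 3,5-dimethoxy-4-alkoxyphenyl ring are equivalent, so either closure gives the 6,8-dimethoxy-7-alkoxy pattern. Chemoselectivity is secured by the side chain, which offers only an E-1,2-disubstituted alkene that reacts slowly with singlet oxygen, a non-oxidisable tertiary alcohol and an epoxide that should survive the mild, room-temperature conditions.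

Compound list
1 | geraniol, (2E)-3,7-dimethylocta-2,6-dien-1-ol | CC(C)=CCC/C(C)=C/CO | starting material
2 | (2R,3R)-2,3-epoxygeraniol, [(2R,3R)-3-methyl-3-(4-methylpent-3-en-1-yl)oxiran-2-yl]methanol | OC[C@H]1O[C@]1(C)CCC=C(C)C | intermediate
3 | [(2R,3R)-3-[(E)-4-hydroperoxy-4-methylpent-2-en-1-yl]-3-methyloxiran-2-yl]methanol (tertiary allylic hydroperoxide, formed and reduced in the flask) | OC[C@H]1O[C@]1(C)C/C=C/C(C)(C)OO | intermediate
4 | [(2R,3R)-3-[(E)-4-hydroxy-4-methylpent-2-en-1-yl]-3-methyloxiran-2-yl]methanol | OC[C@H]1O[C@]1(C)C/C=C/C(C)(C)O | intermediate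
5 | sinapic acid, (E)-3-(4-hydroxy-3,5-dimethoxyphenyl)acrylic acid | COc1cc(/C=C/C(O)=O)cc(OC)c1O | starting material
6 | methyl sinapate, methyl (E)-3-(4-hydroxy-3,5-dimethoxyphenyl)acrylate | COC(=O)/C=C/c1cc(OC)c(O)c(OC)c1 | intermediate
7 | methyl (E)-3-(4-{[(2R,3R)-3-[(E)-4-hydroxy-4-methylpent-2-en-1-yl]-3-methyloxiran-2-yl]methoxy}-3,5-dimethoxyphenyl)acrylate | COC(=O)/C=C/c1cc(OC)c(OC[C@H]2O[C@]2(C)C/C=C/C(C)(C)O)c(OC)c1 | intermediate
8 | (E)-3-(4-{[(2R,3R)-3-[(E)-4-hydroxy-4-methylpent-2-en-1-yl]-3-methyloxiran-2-yl]methoxy}-3,5-dimethoxyphenyl)acrylic acid | COc1cc(/C=C/C(O)=O)cc(OC)c1OC[C@H]1O[C@]1(C)C/C=C/C(C)(C)O | intermediate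
9 | (Z)-3-(4-{[(2R,3R)-3-[(E)-4-hydroxy-4-methylpent-2-en-1-yl]-3-methyloxiran-2-yl]methoxy}-3,5-dimethoxyphenyl)acrylic acid (Z-acid, formed and consumed in the flask) | COc1cc(/C=C\C(O)=O)cc(OC)c1OC[C@H]1O[C@]1(C)C/C=C/C(C)(C)O | intermediate
10 | CNP0325711.2, 7-{[(2R,3R)-3-[(E)-4-hydroxy-4-methylpent-2-en-1-yl]-3-methyloxiran-2-yl]methoxy}-6,8-dimethoxy-2H-chromen-2-one | COc1cc2ccc(=O)oc2c(OC)c1OC[C@H]1O[C@]1(C)C/C=C/C(C)(C)O | target

Total step count: 6 steps.
Longest linear sequence: 5 steps (steps 1, 2, 4, 5 and 6, from geraniol); step 3 is a one-step side branch from sinapic acid.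

Steps most likely to fail

Step 6. The cascade may stall at the E/Z photoequilibrium, because a Z-acid without a β-substituent stays conjugated and can be re-excited. The electron-rich coumarin may also be oxidised further, or the epoxide may be slowly solvolysed in the methanolic carboxylic acid medium. The fallback gives up the late lactonisation and uses a ready-made coumarin. It sets out from diol 4, whose primary hydroxyl is coupled under the Mitsunobu conditions of step 4 (PPh3, DIAD, THF, 0 °C to rt) with purchased isofraxidin (7-hydroxy-6,8-dimethoxycoumarin, COc1cc2ccc(=O)oc2c(OC)c1O). It comes back to the route at target 10 directly and makes no new intermediate (F0).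

Step 2. Hydrogen abstraction from the cis methyl group instead of the chain CH2 diverts material into the secondary hydroperoxide, so regioselectivity and throughput may be poor. The fallback controls the regiochemistry with selenium chemistry and sets out from geraniol 1.
- Acetylation (Ac2O, pyridine) gives geranyl acetate F1.
- mCPBA (CH2Cl2, 0 °C) epoxidises the more electron-rich distal alkene to give racemic 6,7-epoxygeranyl acetate F2.
- Sodium phenylselenide (PhSeSePh, NaBH4, EtOH) opens the epoxide at the less substituted C6 to give hydroxy selenide F3.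
- H2O2 oxidises selenium, and the selenoxide eliminates syn toward C5, the only neighbouring carbon that bears hydrogen, to give (2E,5E)-7-hydroxy-3,7-dimethylocta-2,5-dien-1-yl acetate F4.
- K2CO3 in MeOH removes the acetate to give (2E,5E)-3,7-dimethylocta-2,5-diene-1,7-diol F5.
- Katsuki–Sharpless epoxidation of F5 under the conditions of step 1 (D-(−)-DET) acts on the primary allylic alcohol and not on the tertiary one, and comes back to the route at diol 4.

Step 4. Displacement of the alkoxyphosphonium ion by the doubly ortho-substituted phenoxide may be slow, which would let the activated epoxy alcohol decompose or be captured by the hydrazide. The fallback is a Williamson alkylation and sets out from diol 4. Selective sulfonylation of the primary hydroxyl (TsCl, Et3N, DMAP cat., CH2Cl2, 0 °C) gives the primary tosylate F6. Heating F6 with methyl sinapate 6 and K2CO3 in DMF at 50 °C displaces the tosylate at CH2 and comes back to the route at ester 7.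

Further compounds
F0 | step 6 | none | none
F1 | step 2 | geranyl acetate | CC(C)=CCC/C(C)=C/COC(C)=O
F2 | step 2 | 6,7-epoxygeranyl acetate (racemic at the epoxide) | CC(=O)OC/C=C(\C)CCC1OC1(C)C
F3 | step 2 | (E)-7-hydroxy-3,7-dimethyl-6-(phenylselanyl)oct-2-en-1-yl acetate (racemic) | CC(=O)OC/C=C(\C)CCC([Se]c1ccccc1)C(C)(C)O
F4 | step 2 | (2E,5E)-7-hydroxy-3,7-dimethylocta-2,5-dien-1-yl acetate | CC(=O)OC/C=C(\C)C/C=C/C(C)(C)O
F5 | step 2 | (2E,5E)-3,7-dimethylocta-2,5-diene-1,7-diol | OC/C=C(\C)C/C=C/C(C)(C)O
F6 | step 4 | [(2R,3R)-3-[(E)-4-hydroxy-4-methylpent-2-en-1-yl]-3-methyloxiran-2-yl]methyl 4-methylbenzenesulfonate | Cc1ccc(cc1)S(=O)(=O)OC[C@H]1O[C@]1(C)C/C=C/C(C)(C)O
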